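**Plan**

Locants: indane C1 (diarylmethine), C2 (isopropylidene carbon), C3 (CH2), C3a/C7a (fusion carbons, C3a next to C3), C6–OH and C7–CHO on ring A; ring B is the benzodioxane arene, whose O1′ sits next to the carbon bound to C1.
Retrosynthesis: CHO ⇐ CH2OH; cut C3–C3a with allylic transposition to the open tertiary allylic alcohol Ar2CH–C(=CH2)–CMe2OH; cut both C–CH3 bonds and the O1′–CH dioxane bond back to an α-methylene dihydrocoumarin carrying an epoxide; cut the exo-CH2, the C1–ring A bond (coumarin + arylboronic acid) and the aryl O–CH2 ether bond.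
Forward: a coumarin on ring B (temporary lactone ring) is arylated at C4 (= C1) and methylenated; MeLi then opens it so that the lactone carbonyl carbon becomes CMe2 and the freed phenoxide closes the dioxane on the epoxide; the indane ring is closed last but one, and the aldehyde is made by oxidation.
Enabling feature: C3a is para to the C6 hydroxyl of ring A and is the only free position ortho to C7a, while C2 is the central carbon of a 1,1-dimethylallyl unit whose free terminus is C3. An η3-allylpalladium cation over C3–C2–CMe2 can therefore be captured by the phenol para carbon, which closes the five-membered ring and puts the double bond in the isopropylidene position in the same event.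
Stereochemistry: C1 comes from the (S)-SEGPHOS/rhodium conjugate arylation of the coumarin; the dioxane carbon comes from Sharpless epoxidation of prenol (D-tartrate) and inversion in the 6-exo epoxide opening.

Key step: step 12

Remark: 2-hydroxy-3-methoxy-5-methylbenzaldehyde and 2-bromo-6-hydroxybenzaldehyde are taken as commercial; the C1 descriptor changes between intermediates only because CIP priorities change, the spatial arrangement stays the same.

**Route**

Step 1
Reactants: 1 3-methylbut-2-en-1-ol (prenol)
Product: 3 [(2R)-3,3-dimethyloxiran-2-yl]methyl 4-methylbenzenesulfonate, via epoxy alcohol 2 (not isolated)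
Conditions: Ti(OiPr)4 (5 mol %), D-(−)-diisopropyl tartrate (7 mol %), cumene hydroperoxide, 4 Å MS, CH2Cl2, −20 °C; then TsCl, Et3N, DMAP (cat.), −10 °C
Reagents that add atoms: cumene hydroperoxide, CC(C)(OO)c1ccccc1; 4-methylbenzenesulfonyl chloride, Cc1ccc(cc1)S(Cl)(=O)=O
Why: Sharpless asymmetric epoxidation of a primary allylic alcohol, in which the D-tartrate complex should deliver oxygen to the face that gives the (R)-epoxide (mirror image of the outcome with L-tartrate for 3,3-disubstituted allylic alcohols), followed by in-situ sulfonylation because the small epoxy alcohol is water-soluble.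

Step 2
Reactants: 4 2-hydroxy-3-methoxy-5-methylbenzaldehyde
Product: 6 8-methoxy-6-methyl-2H-chromen-2-one, via ethyl (E)-2-hydroxycinnamate 5 (not isolated)
Conditions: Ph3P=CHCO2Et, PhNEt2, reflux
Reagents that add atoms: ethyl (triphenylphosphoranylidene)acetate, CCOC(=O)C=P(c1ccccc1)(c1ccccc1)c1ccccc1
Why: Wittig olefination of the salicylaldehyde followed by thermal E/Z equilibration and lactonisation is the classical coumarin synthesis, and the lactone is a temporary ring that masks the ring B phenol oxygen and locks the enoate in the cis geometry needed for step 8.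

Step 3
Reactants: 6 8-methoxy-6-methyl-2H-chromen-2-one
Product: 7 8-hydroxy-6-methyl-2H-chromen-2-one
Conditions: BBr3, CH2Cl2, −78 °C to rt; H2O
Reagents that add atoms: none
Why: Lewis-acid cleavage of the aryl methyl ether by BBr3, to which the coumarin lactone is inert.

Step 4
Reactants: 7 8-hydroxy-6-methyl-2H-chromen-2-one; 3 [(2R)-3,3-dimethyloxiran-2-yl]methyl 4-methylbenzenesulfonate
Product: 8 8-{[(2R)-3,3-dimethyloxiran-2-yl]methoxy}-6-methyl-2H-chromen-2-one
Conditions: K2CO3, DMF, 50 °C
Reagents that add atoms: none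
Why: Williamson ether synthesis by direct SN2 displacement of the primary tosylate by the phenoxide, which does not touch the epoxide stereocentre.

Step 5
Reactants: 9 2-bromo-6-hydroxybenzaldehyde
Product: 10 3-bromo-2-(hydroxymethyl)phenol
Conditions: NaBH4, MeOH, 0 °C
Reagents that add atoms: none
Why: Hydride reduction of the aldehyde to the benzylic alcohol, so that phenol and benzylic oxygen can be masked together in one ring.

Step 6
Reactants: 10 3-bromo-2-(hydroxymethyl)phenol
Product: 11 5-bromo-2,2-dimethyl-4H-1,3-benzodioxine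
Conditions: Me2C(OMe)2, PPTS (cat.), acetone, rt
Reagents that add atoms: 2,2-dimethoxypropane, COC(C)(C)OC
Why: Acid-catalysed transketalisation gives the six-membered acetonide, which is stable to the organometallic and basic steps that follow.

Step 7
Reactants: 11 5-bromo-2,2-dimethyl-4H-1,3-benzodioxine
Product: 13 (2,2-dimethyl-4H-1,3-benzodioxin-5-yl)boronic acid, via aryllithium 12 (not isolated)
Conditions: n-BuLi, THF, −78 °C; B(OiPr)3, −78 °C to rt; aq. NH4Cl
Reagents that add atoms: triisopropyl borate, CC(C)OB(OC(C)C)OC(C)C; water, O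
Why: Bromine–lithium exchange, borylation and mild hydrolysis is the standard arylboronic acid synthesis, and the aryllithium is meta to the ring oxygen so it cannot rearrange.

Step 8
Reactants: 8 8-{[(2R)-3,3-dimethyloxiran-2-yl]methoxy}-6-methyl-2H-chromen-2-one; 13 (2,2-dimethyl-4H-1,3-benzodioxin-5-yl)boronic acid
Product: 14 (4S)-4-(2,2-dimethyl-4H-1,3-benzodioxin-5-yl)-8-{[(2R)-3,3-dimethyloxiran-2-yl]methoxy}-6-methyl-3,4-dihydro-2H-chromen-2-one
Conditions: Rh(acac)(C2H4)2 (3 mol %), (S)-SEGPHOS (3.3 mol %), 13 (3 equiv), dioxane/H2O 10:1, 60 °C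
Reagents that add atoms: none
Why: Hayashi–Miyaura rhodium-catalysed asymmetric 1,4-addition of an arylboronic acid to a coumarin, in which the rigid cis-enoate binds the (S)-SEGPHOS aryl-rhodium complex through one face so that aryl transfer to C4 should give the (4S)-lactone (with coumarins the (R)-ligand is known to deliver the aryl group to the opposite face), and this sets C1 of the target.

Step 9
Reactants: 14 (4S)-4-(2,2-dimethyl-4H-1,3-benzodioxin-5-yl)-8-{[(2R)-3,3-dimethyloxiran-2-yl]methoxy}-6-methyl-3,4-dihydro-2H-chromen-2-one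
Product: 17 (4S)-4-(2,2-dimethyl-4H-1,3-benzodioxin-5-yl)-8-{[(2R)-3,3-dimethyloxiran-2-yl]methoxy}-6-methyl-3-methylidene-3,4-dihydro-2H-chromen-2-one, via Mannich base 15 (not isolated), via ammonium iodide 16 (not isolated)
Conditions: LiN(SiMe3)2, THF, −78 °C; Me2N=CH2+ I−, −78 to 0 °C; MeI, CH2Cl2, rt; aq. NaHCO3
Reagents that add atoms: N,N-dimethylmethyleneiminium iodide, C=[N+](C)C.[I-]
Why: α-Methylenation of a lactone by Mannich reaction of its lithium enolate, N-methylation and Hofmann-type β-elimination under bicarbonate, conditions mild enough that the exocyclic double bond should not migrate into the ring and the C4 stereocentre is kept.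

Step 10
Reactants: 17 (4S)-4-(2,2-dimethyl-4H-1,3-benzodioxin-5-yl)-8-{[(2R)-3,3-dimethyloxiran-2-yl]methoxy}-6-methyl-3-methylidene-3,4-dihydro-2H-chromen-2-one
Product: 20 (4R)-4-(2,2-dimethyl-4H-1,3-benzodioxin-5-yl)-4-[(3S)-3-(2-hydroxypropan-2-yl)-7-methyl-2,3-dihydro-1,4-benzodioxin-5-yl]-2-methyl-3-methylidenebutan-2-ol, via enone 18 (not isolated), via epoxy phenol 19 (not isolated)
Conditions: MeLi (4 equiv), CeCl3 (4 equiv), THF, −78 °C; aq. work-up; K2CO3 (0.3 equiv), MeOH, 45 °C
Reagents that add atoms: methyllithium, [Li]C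
Why: Methylcerium addition goes 1,2 twice to the aryl lactone (through the enone), turning the lactone carbonyl carbon into the CMe2OH carbon and releasing the ring B phenol, whose phenoxide then opens the epoxide at its secondary carbon in a base-mediated 6-exo-tet SN2 reaction with inversion to set the (S)-dioxane stereocentre.

Step 11
Reactants: 20 (4R)-4-(2,2-dimethyl-4H-1,3-benzodioxin-5-yl)-4-[(3S)-3-(2-hydroxypropan-2-yl)-7-methyl-2,3-dihydro-1,4-benzodioxin-5-yl]-2-methyl-3-methylidenebutan-2-ol
Product: 21 (4R)-4-[3-hydroxy-2-(hydroxymethyl)phenyl]-4-[(3S)-3-(2-hydroxypropan-2-yl)-7-methyl-2,3-dihydro-1,4-benzodioxin-5-yl]-2-methyl-3-methylidenebutan-2-ol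
Conditions: PPTS (0.2 equiv), MeOH, 40 °C
Reagents that add atoms: none
Why: Mild acid-catalysed transketalisation to methanol removes the acetonide, and the pyridinium acid is too weak to ionise the tertiary allylic alcohol at a useful rate.

Step 12
Reactants: 21 (4R)-4-[3-hydroxy-2-(hydroxymethyl)phenyl]-4-[(3S)-3-(2-hydroxypropan-2-yl)-7-methyl-2,3-dihydro-1,4-benzodioxin-5-yl]-2-methyl-3-methylidenebutan-2-ol
Product: 22 (3S)-4-(hydroxymethyl)-3-[(3S)-3-(2-hydroxypropan-2-yl)-7-methyl-2,3-dihydro-1,4-benzodioxin-5-yl]-2-(propan-2-ylidene)-2,3-dihydro-1H-inden-5-ol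
Conditions: Pd(PPh3)4 (5 mol %), Et3B (30 mol %), THF, 50 °C
Reagents that add atoms: none
Why: Proposed new method: Et3B-assisted ionisation of the tertiary allylic C–O bond by zerovalent palladium should give the η3-allylpalladium cation over C3–C2–CMe2, the departing hydroxide deprotonates the C6 phenol, and the phenoxide attacks the unsubstituted terminus C3 through its para carbon C3a on the face anti to palladium before the dienone tautomerises back to the phenol, so that ring closure and the 1,3-transposition that creates the tetrasubstituted isopropylidene alkene are one event that releases only water. The closest known reaction types are the palladium-catalysed intramolecular Friedel–Crafts-type allylic alkylation of phenols (Tsuji–Trost manifold), the Et3B-promoted C-allylation of naphthols and benzenepolyols with free allylic alcohols such as 2-methylbut-3-en-2-ol, and the ring-closing step of palladium trimethylenemethane cycloadditions; not yet shown is a simple phenol carbon closing onto an allyl terminus when the tether leaves from the central allyl carbon. The five-membered ring closes in a mode that is formally 5-endo with respect to the allyl unit, since C2 and C3 both end up in the ring as in the trimethylenemethane closure, and this should be feasible because rotation about C1–C2 and η3/η1 slippage at the CH2 terminus let C3 reach the π face at C3a at an estimated angle of about 60° to both the arene and the allyl plane. No stereocentre is formed, and C1 should keep its configuration because it is not part of the allyl system, has no hydrogen β to palladium in either η1 form and is not deprotonated under these near-neutral conditions. The step needs selectivity for the terminus (attack at CMe2 would also give a five-membered ring), for the arene and for the position, and the substrate secures all three: soft nucleophiles attack the less substituted end of a 1,1-dimethylallyl palladium complex, only ring A carries a free phenol whereas ring B is a diether, and C3a is both para to the hydroxyl and the only free position ortho to C7a. O-Allylation cannot occur within the molecule across the meta relationship and is reversible between molecules, the benzylic and tertiary hydroxyls are poor nucleophiles toward allylpalladium without strong base, and the second tertiary alcohol is not allylic and cannot ionise.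

Step 13
Reactants: 22 (3S)-4-(hydroxymethyl)-3-[(3S)-3-(2-hydroxypropan-2-yl)-7-methyl-2,3-dihydro-1,4-benzodioxin-5-yl]-2-(propan-2-ylidene)-2,3-dihydro-1H-inden-5-ol
Product: 23 diaporindene H
Conditions: MnO2 (10 equiv), CH2Cl2, rt
Reagents that add atoms: none
Why: MnO2 oxidises benzylic alcohols selectively, so only the ortho-hydroxybenzyl alcohol should be converted into the hydrogen-bonded salicylaldehyde while the tertiary alcohol, the tetrasubstituted alkene and C1 stay untouched.

**Compound list**

1 | 3-methylbut-2-en-1-ol (prenol) | CC(C)=CCO | starting material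
2 | [(2R)-3,3-dimethyloxiran-2-yl]methanol | OC[C@H]1OC1(C)C | intermediate
3 | [(2R)-3,3-dimethyloxiran-2-yl]methyl 4-methylbenzenesulfonate | Cc1ccc(cc1)S(=O)(=O)OC[C@H]1OC1(C)C | intermediate
4 | 2-hydroxy-3-methoxy-5-methylbenzaldehyde | COc1cc(C)cc(C=O)c1O | starting material
5 | ethyl (E)-3-(2-hydroxy-3-methoxy-5-methylphenyl)prop-2-enoate | CCOC(=O)/C=C/c1cc(C)cc(OC)c1O | intermediate
6 | 8-methoxy-6-methyl-2H-chromen-2-one | COc1cc(C)cc2ccc(=O)oc12 | intermediate
7 | 8-hydroxy-6-methyl-2H-chromen-2-one | Oc1cc(C)cc2ccc(=O)oc12 | intermediate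
8 | 8-{[(2R)-3,3-dimethyloxiran-2-yl]methoxy}-6-methyl-2H-chromen-2-one | O=c1ccc2cc(C)cc(OC[C@H]3OC3(C)C)c2o1 | intermediate
9 | 2-bromo-6-hydroxybenzaldehyde | O=Cc1c(O)cccc1Br | starting material
10 | 3-bromo-2-(hydroxymethyl)phenol | OCc1c(O)cccc1Br | intermediate
11 | 5-bromo-2,2-dimethyl-4H-1,3-benzodioxine | CC1(C)OCc2c(Br)cccc2O1 | intermediate
12 | (2,2-dimethyl-4H-1,3-benzodioxin-5-yl)lithium | [Li]c1cccc2OC(C)(C)OCc12 | intermediate
13 | (2,2-dimethyl-4H-1,3-benzodioxin-5-yl)boronic acid | CC1(C)OCc2c(B(O)O)cccc2O1 | intermediate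
14 | (4S)-4-(2,2-dimethyl-4H-1,3-benzodioxin-5-yl)-8-{[(2R)-3,3-dimethyloxiran-2-yl]methoxy}-6-methyl-3,4-dihydro-2H-chromen-2-one | O=C1C[C@@H](c2cccc3OC(C)(C)OCc23)c2cc(C)cc(OC[C@H]3OC3(C)C)c2O1 | intermediate
15 | (4S)-3-[(dimethylamino)methyl]-4-(2,2-dimethyl-4H-1,3-benzodioxin-5-yl)-8-{[(2R)-3,3-dimethyloxiran-2-yl]methoxy}-6-methyl-3,4-dihydro-2H-chromen-2-one (mixture of C3 epimers) | O=C1C(CN(C)C)[C@@H](c2cccc3OC(C)(C)OCc23)c2cc(C)cc(OC[C@H]3OC3(C)C)c2O1 | intermediate
16 | 1-[(4S)-4-(2,2-dimethyl-4H-1,3-benzodioxin-5-yl)-8-{[(2R)-3,3-dimethyloxiran-2-yl]methoxy}-6-methyl-2-oxo-3,4-dihydro-2H-chromen-3-yl]-N,N,N-trimethylmethanaminium iodide (mixture of C3 epimers) | O=C1C(C[N+](C)(C)C)[C@@H](c2cccc3OC(C)(C)OCc23)c2cc(C)cc(OC[C@H]3OC3(C)C)c2O1.[I-] | intermediate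
17 | (4S)-4-(2,2-dimethyl-4H-1,3-benzodioxin-5-yl)-8-{[(2R)-3,3-dimethyloxiran-2-yl]methoxy}-6-methyl-3-methylidene-3,4-dihydro-2H-chromen-2-one | O=C1C(=C)[C@@H](c2cccc3OC(C)(C)OCc23)c2cc(C)cc(OC[C@H]3OC3(C)C)c2O1 | intermediate
18 | (4S)-4-(2,2-dimethyl-4H-1,3-benzodioxin-5-yl)-4-(3-{[(2R)-3,3-dimethyloxiran-2-yl]methoxy}-2-hydroxy-5-methylphenyl)-3-methylidenebutan-2-one | C=C(C(C)=O)[C@@H](c1cccc2OC(C)(C)OCc12)c1cc(C)cc(OC[C@H]2OC2(C)C)c1O | intermediate
19 | (4R)-4-(2,2-dimethyl-4H-1,3-benzodioxin-5-yl)-4-(3-{[(2R)-3,3-dimethyloxiran-2-yl]methoxy}-2-hydroxy-5-methylphenyl)-2-methyl-3-methylidenebutan-2-ol | C=C(C(C)(C)O)[C@@H](c1cccc2OC(C)(C)OCc12)c1cc(C)cc(OC[C@H]2OC2(C)C)c1O | intermediate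
20 | (4R)-4-(2,2-dimethyl-4H-1,3-benzodioxin-5-yl)-4-[(3S)-3-(2-hydroxypropan-2-yl)-7-methyl-2,3-dihydro-1,4-benzodioxin-5-yl]-2-methyl-3-methylidenebutan-2-ol | C=C(C(C)(C)O)[C@@H](c1cccc2OC(C)(C)OCc12)c1cc(C)cc2c1O[C@H](C(C)(C)O)CO2 | intermediate
21 | (4R)-4-[3-hydroxy-2-(hydroxymethyl)phenyl]-4-[(3S)-3-(2-hydroxypropan-2-yl)-7-methyl-2,3-dihydro-1,4-benzodioxin-5-yl]-2-methyl-3-methylidenebutan-2-ol | C=C(C(C)(C)O)[C@@H](c1cccc(O)c1CO)c1cc(C)cc2c1O[C@H](C(C)(C)O)CO2 | intermediate
22 | (3S)-4-(hydroxymethyl)-3-[(3S)-3-(2-hydroxypropan-2-yl)-7-methyl-2,3-dihydro-1,4-benzodioxin-5-yl]-2-(propan-2-ylidene)-2,3-dihydro-1H-inden-5-ol | CC(C)=C1Cc2ccc(O)c(CO)c2[C@H]1c1cc(C)cc2c1O[C@H](C(C)(C)O)CO2 | intermediate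
23 | diaporindene H, (3S)-5-hydroxy-3-[(3S)-3-(2-hydroxypropan-2-yl)-7-methyl-2,3-dihydro-1,4-benzodioxin-5-yl]-2-(propan-2-ylidene)-2,3-dihydro-1H-indene-4-carbaldehyde | CC(C)=C1Cc2ccc(O)c(C=O)c2[C@H]1c1cc(C)cc2c1O[C@H](C(C)(C)O)CO2 | target

**Step count and risks**

Total step count: 13. Longest linear sequence: 9 steps (steps 2, 3, 4, 8, 9, 10, 11, 12, 13 from compound 4; the branch from compound 9 through steps 5, 6, 7 is equally long).

The three steps most likely to fail:

Step 12 (proposed new method). The endo-type closure of the phenol carbon onto the allylpalladium terminus may be too slow, so that reversible intermolecular O-allylation builds up oligomers or β-hydride loss from the methyl groups drains the allyl complex into a diene. The fallback inverts the polarity of ring A and fixes the bond position by a carbon–halogen bond. It sets out from 21: para-selective bromination of the free phenol (n-Bu4NBr3, CH2Cl2/MeOH, 0 °C) should give (4R)-4-[6-bromo-3-hydroxy-2-(hydroxymethyl)phenyl]-4-[(3S)-3-(2-hydroxypropan-2-yl)-7-methyl-2,3-dihydro-1,4-benzodioxin-5-yl]-2-methyl-3-methylidenebutan-2-ol F1. A nickel-catalysed reductive cross-electrophile coupling of the aryl bromide with the allylic alcohol activated in situ (NiBr2(dme), 2,2′-bipyridine, Mn powder, ZrCl4 co-catalyst, DMA) then closes the same C3–C3a bond by reductive elimination at the less hindered allyl terminus and comes back to the route at 22.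

Step 8. Transmetalation and insertion of the ortho-substituted arylboronic acid may be slower than its protodeboronation, leaving the coumarin unconverted. The fallback sets out from 8 and installs the aryl group at the coumarin oxidation level: oxidative Heck coupling of 8 with 13 (Pd(OAc)2, 1,10-phenanthroline, O2, DMF) should give 4-(2,2-dimethyl-4H-1,3-benzodioxin-5-yl)-8-{[(2R)-3,3-dimethyloxiran-2-yl]methoxy}-6-methyl-2H-chromen-2-one F2. Asymmetric conjugate reduction with CuH generated from Cu(OAc)2 and (EtO)2MeSiH, using the DTBM-SEGPHOS enantiomer that delivers hydride to the required face (t-BuOH, toluene), then sets C1 and comes back to the route at 14.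

Step 9. The lithium enolate of the aryl lactone may fragment to a ketene and a phenoxide on warming, or the exocyclic double bond of the product may migrate into the ring to give the aromatic 3-methylcoumarin, which erases C1. The fallback sets out from 14 and opens the lactone before the methylene group is introduced. K2CO3 in MeOH should give methyl (3S)-3-(2,2-dimethyl-4H-1,3-benzodioxin-5-yl)-3-[(3S)-3-(2-hydroxypropan-2-yl)-7-methyl-2,3-dihydro-1,4-benzodioxin-5-yl]propanoate F3 by methanolysis, with the freed phenoxide closing the dioxane on the epoxide. α-Methylenation of this open-chain ester (LiN(iPr)2, Me2N=CH2+ I−; MeI; aq. NaHCO3) gives methyl 2-[(S)-(2,2-dimethyl-4H-1,3-benzodioxin-5-yl)[(3S)-3-(2-hydroxypropan-2-yl)-7-methyl-2,3-dihydro-1,4-benzodioxin-5-yl]methyl]prop-2-enoate F4, and MeLi/CeCl3 in THF at −78 °C converts it into the tertiary allylic alcohol, coming back to the route at 20.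

Further compounds
F1 | step 12 | (4R)-4-[6-bromo-3-hydroxy-2-(hydroxymethyl)phenyl]-4-[(3S)-3-(2-hydroxypropan-2-yl)-7-methyl-2,3-dihydro-1,4-benzodioxin-5-yl]-2-methyl-3-methylidenebutan-2-ol | C=C(C(C)(C)O)[C@@H](c1c(Br)ccc(O)c1CO)c1cc(C)cc2c1O[C@H](C(C)(C)O)CO2
F2 | step 8 | 4-(2,2-dimethyl-4H-1,3-benzodioxin-5-yl)-8-{[(2R)-3,3-dimethyloxiran-2-yl]methoxy}-6-methyl-2H-chromen-2-one | O=c1cc(-c2cccc3OC(C)(C)OCc23)c2cc(C)cc(OC[C@H]3OC3(C)C)c2o1
F3 | step 9 | methyl (3S)-3-(2,2-dimethyl-4H-1,3-benzodioxin-5-yl)-3-[(3S)-3-(2-hydroxypropan-2-yl)-7-methyl-2,3-dihydro-1,4-benzodioxin-5-yl]propanoate | COC(=O)C[C@@H](c1cccc2OC(C)(C)OCc12)c1cc(C)cc2c1O[C@H](C(C)(C)O)CO2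
F4 | step 9 | methyl 2-[(S)-(2,2-dimethyl-4H-1,3-benzodioxin-5-yl)[(3S)-3-(2-hydroxypropan-2-yl)-7-methyl-2,3-dihydro-1,4-benzodioxin-5-yl]methyl]prop-2-enoate | C=C(C(=O)OC)[C@@H](c1cccc2OC(C)(C)OCc12)c1cc(C)cc2c1O[C@H](C(C)(C)O)CO2
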